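**Retrosynthetic overview**

1. Bannamurpanisin is traced back to its 3-bromo derivative, from which the C3–Br bond is removed by hydrogenolysis.
2. The strategy rests on C3, the only hydrogen-bearing carbon of the pyranone ring C, which lies between the aryl-bearing C2 and the carbonyl carbon C4. Taking C3 out leaves a 2-aryl-3-oxybenzofuran, so ring C is cut at C2–C3 and C3–C4 into a 3-silyloxybenzofuran and dibromocarbene (one-carbon ring expansion).
3. The silyloxybenzofuran comes from a 2-arylbenzofuran-3(2H)-one, closed at O1–C2 by intramolecular O-alkylation of an α-bromo-2'-hydroxydeoxybenzoin.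
4. The deoxybenzoin comes from Friedel–Crafts acylation with ortho-demethylation of 1,2,3,5-tetramethoxybenzene by (3,4,5-trimethoxyphenyl)acetyl chloride.
5. Ring order: rings A and B are purchased, the furan ring is closed first (step 4) and is then enlarged to ring C (step 5).

Key step: step 5

Remark: compounds 6, 7 and 10 carry stereocentres and are formed as racemates; all of these centres become sp2 again before the achiral target, so no stereocontrol is required.

**Route**

Step 1
Reactants: 1 (3,4,5-trimethoxyphenyl)acetic acid
Product: 2 (3,4,5-trimethoxyphenyl)acetyl chloride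
Conditions: (COCl)2, DMF (cat.), CH2Cl2, 0 °C to rt; volatiles removed, used crude
Reagents that add atoms: oxalyl chloride, ClC(=O)C(=O)Cl
Why: Acid chloride formation through the chloroiminium species from DMF is standard for arylacetic acids and does not touch aryl methyl ethers.

Step 2
Reactants: 2 (3,4,5-trimethoxyphenyl)acetyl chloride; 3 1,2,3,5-tetramethoxybenzene
Product: 5 1-(2-hydroxy-3,4,6-trimethoxyphenyl)-2-(3,4,5-trimethoxyphenyl)ethan-1-one, via tetramethoxy ketone 4 (not isolated)
Conditions: AlCl3 (2 equiv), Et2O, 0 °C to rt; then ice and dilute aq HCl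
Reagents that add atoms: none
Why: Friedel–Crafts acylation at one of the two equivalent free positions of 3 (each flanked by two methoxy groups and para to a third) is followed in the same flask by aluminium-chelate-assisted cleavage of the more crowded ortho methoxy group, the one lying between the new carbonyl and a neighbouring methoxy group, which should give the hydrogen-bonded phenol that becomes O1.

Step 3
Reactants: 5 1-(2-hydroxy-3,4,6-trimethoxyphenyl)-2-(3,4,5-trimethoxyphenyl)ethan-1-one
Product: 6 2-bromo-1-(2-hydroxy-3,4,6-trimethoxyphenyl)-2-(3,4,5-trimethoxyphenyl)ethan-1-one (racemic)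
Conditions: CuBr2 (2.1 equiv), EtOAc–CHCl3 (1:1), reflux
Reagents that add atoms: copper dibromide, Br[Cu]Br
Why: α-Bromination of an enolisable ketone with CuBr2 (King–Ostrum conditions) should take place at the readily enolised benzylic α-carbon, because the heterogeneous divalent copper bromide is much less prone than Br2 to brominate the arene rings; the new stereocentre is formed racemic and is lost in step 4.

Step 4
Reactants: 6 2-bromo-1-(2-hydroxy-3,4,6-trimethoxyphenyl)-2-(3,4,5-trimethoxyphenyl)ethan-1-one
Product: 8 tert-butyl{[4,6,7-trimethoxy-2-(3,4,5-trimethoxyphenyl)-1-benzofuran-3-yl]oxy}dimethylsilane, via racemic benzofuranone 7 (not isolated)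
Conditions: Et3N (3 equiv), MeCN, rt, argon; then TBSOTf (1.3 equiv), 0 °C
Reagents that add atoms: tert-butyldimethylsilyl trifluoromethanesulfonate (TBSOTf), CC(C)(C)[Si](C)(C)OS(=O)(=O)C(F)(F)F
Why: Intramolecular Williamson O-alkylation (5-exo-tet) of the phenoxide on the secondary benzylic α-bromide closes the furanone ring, and soft enolisation with Et3N and the silyl triflate then traps the ketone on oxygen as the aromatic 3-silyloxybenzofuran before its air-sensitive C2–H can autoxidise.

Step 5
Reactants: 8 tert-butyl{[4,6,7-trimethoxy-2-(3,4,5-trimethoxyphenyl)-1-benzofuran-3-yl]oxy}dimethylsilane; 9 bromoform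
Product: 12 3-bromo-5,7,8-trimethoxy-2-(3,4,5-trimethoxyphenyl)-4H-chromen-4-one, via dibromocyclopropane adduct 10 (not isolated), via silyloxyflavylium bromide 11 (not isolated)
Conditions: CHBr3 (3 equiv, added slowly), KOtBu (3 equiv), toluene, −20 °C to rt, argon
Reagents that add atoms: bromoform, BrC(Br)Br
Why: Proposed new method: dibromocarbene, released by α-elimination from the tribromomethyl anion, should add as an electrophile to the C2=C3 bond of the furan ring of 8 (the future C2 and C4 of the flavone) to give the cis-fused dibromocyclopropane 10. Loss of one bromide from 10 with disrotatory cleavage of the bond common to the three- and five-membered rings should then lead to the 3-bromo-4-silyloxyflavylium bromide 11, and attack of bromide on silicon frees the chromone carbonyl of 12. The closest known reaction types are the dihalocarbene ring expansion of cyclic silyl enol ethers to 2-halo-enones with one more ring carbon and the Ciamician–Dennstedt enlargement of indoles and benzofurans by halocarbenes, neither of which has been shown on a 2-aryl-3-silyloxybenzofuran. Ring C is closed not by a cyclisation but by expansion of the furan from five to six members, the carbene carbon becoming C3 and forming the C2–C3 and C3–C4 bonds, with the aromatic 4-oxypyrylium cation as driving force. No stereocentre remains, since the two made in 10 are flattened on ring opening. The step needs chemoselective addition to the enol ether bond over the two trimethoxyarene rings, which the donation of both the ring oxygen and the silyloxy oxygen into that bond should secure, and cleavage of the internal cyclopropane bond, which the oxygen-stabilised cation dictates.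

Step 6
Reactants: 12 3-bromo-5,7,8-trimethoxy-2-(3,4,5-trimethoxyphenyl)-4H-chromen-4-one
Product: 13 5,7,8-trimethoxy-2-(3,4,5-trimethoxyphenyl)-4H-chromen-4-one (bannamurpanisin)
Conditions: H2 (1 atm), 10% Pd/C, Et3N (2 equiv), EtOAc–MeOH, rt, stopped after one equivalent of H2
Reagents that add atoms: none
Why: Catalytic hydrogenolysis of the vinylic C3–Br bond of a 3-bromochromone over palladium with an amine as HBr scavenger is faster than saturation of the conjugated, aryl-substituted C2=C3 bond, so the flavone should be left intact.

**Compound list**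

1 | (3,4,5-trimethoxyphenyl)acetic acid | COc1cc(CC(=O)O)cc(OC)c1OC | starting material
2 | (3,4,5-trimethoxyphenyl)acetyl chloride | COc1cc(CC(=O)Cl)cc(OC)c1OC | intermediate
3 | 1,2,3,5-tetramethoxybenzene | COc1cc(OC)c(OC)c(OC)c1 | starting material
4 | 1-(2,3,4,6-tetramethoxyphenyl)-2-(3,4,5-trimethoxyphenyl)ethan-1-one (not isolated) | COc1cc(CC(=O)c2c(OC)cc(OC)c(OC)c2OC)cc(OC)c1OC | intermediate
5 | 1-(2-hydroxy-3,4,6-trimethoxyphenyl)-2-(3,4,5-trimethoxyphenyl)ethan-1-one | COc1cc(CC(=O)c2c(OC)cc(OC)c(OC)c2O)cc(OC)c1OC | intermediate
6 | 2-bromo-1-(2-hydroxy-3,4,6-trimethoxyphenyl)-2-(3,4,5-trimethoxyphenyl)ethan-1-one (racemic) | COc1cc(C(Br)C(=O)c2c(OC)cc(OC)c(OC)c2O)cc(OC)c1OC | intermediate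
7 | 4,6,7-trimethoxy-2-(3,4,5-trimethoxyphenyl)-1-benzofuran-3(2H)-one (racemic, not isolated) | COc1cc(OC)c2c(c1OC)OC(c1cc(OC)c(OC)c(OC)c1)C2=O | intermediate
8 | tert-butyl{[4,6,7-trimethoxy-2-(3,4,5-trimethoxyphenyl)-1-benzofuran-3-yl]oxy}dimethylsilane | COc1cc(OC)c2c(O[Si](C)(C)C(C)(C)C)c(-c3cc(OC)c(OC)c(OC)c3)oc2c1OC | intermediate
9 | bromoform | BrC(Br)Br | starting material
10 | 1,1-dibromo-6b-[(tert-butyldimethylsilyl)oxy]-3,4,6-trimethoxy-1a-(3,4,5-trimethoxyphenyl)-1a,6b-dihydro-1H-cyclopropa[b][1]benzofuran (racemic, cis-fused by necessity, not isolated) | COc1cc(OC)c2c(c1OC)OC1(c3cc(OC)c(OC)c(OC)c3)C(Br)(Br)C21O[Si](C)(C)C(C)(C)C | intermediate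
11 | 3-bromo-4-[(tert-butyldimethylsilyl)oxy]-5,7,8-trimethoxy-2-(3,4,5-trimethoxyphenyl)chromenylium bromide (not isolated) | COc1cc(OC)c2c(O[Si](C)(C)C(C)(C)C)c(Br)c(-c3cc(OC)c(OC)c(OC)c3)[o+]c2c1OC.[Br-] | intermediate
12 | 3-bromo-5,7,8-trimethoxy-2-(3,4,5-trimethoxyphenyl)-4H-chromen-4-one | COc1cc(OC)c2c(=O)c(Br)c(-c3cc(OC)c(OC)c(OC)c3)oc2c1OC | intermediate
13 | 5,7,8-trimethoxy-2-(3,4,5-trimethoxyphenyl)-4H-chromen-4-one (bannamurpanisin) | COc1cc(-c2cc(=O)c3c(OC)cc(OC)c(OC)c3o2)cc(OC)c1OC | target

**Step count**

Total: 6 steps. Longest linear sequence: 6 steps (1 → 2 → 5 → 6 → 8 → 12 → 13).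

**Steps most likely to fail, with fallbacks**

Step 5 (proposed new method). The carbene may fail to reach the fully substituted enol ether bond, which is screened by the silyl group, the peri methoxy group and the 2-aryl ring. The base may also strip the silyl group before addition, or the adduct may open along another path. The fallback uses known flavone chemistry and leaves the ring-expansion idea. It sets out from 3: acetylation with acetyl chloride and AlCl3 in Et2O should give 1-(2,3,4,6-tetramethoxyphenyl)ethan-1-one F1, which loses its crowded ortho methyl group in the same flask to give 1-(2-hydroxy-3,4,6-trimethoxyphenyl)ethan-1-one F2. Claisen–Schmidt condensation of F2 with commercial 3,4,5-trimethoxybenzaldehyde (KOH, EtOH, rt) should give (E)-1-(2-hydroxy-3,4,6-trimethoxyphenyl)-3-(3,4,5-trimethoxyphenyl)prop-2-en-1-one F3. Oxidative cyclisation of F3 with catalytic iodine in DMSO at 130 °C (oxa-Michael closure, then dehydrogenation) comes back to the route at 13.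

Step 3. Electrophilic bromination of ring A at its one free position, para to the phenol, may compete with α-bromination, or a second bromine may enter. The fallback avoids electrophilic halogen and sets out from 5. Regitz diazo transfer with 4-acetamidobenzenesulfonyl azide and DBU in MeCN at 0 °C should give 2-diazo-1-(2-hydroxy-3,4,6-trimethoxyphenyl)-2-(3,4,5-trimethoxyphenyl)ethan-1-one F4. Dirhodium tetraacetate, Rh2(OAc)4 (1 mol%), in CH2Cl2 at rt should then form the rhodium carbene, which inserts into the phenol O–H bond and closes the furanone ring. The fallback comes back to the route at 7, which is silylated in the same flask with Et3N and TBSOTf as in step 4.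

Step 4. The benzofuranone or its enolate may autoxidise at C2, or be alkylated at carbon by unreacted bromide, before the bulky silyl group is in place. The fallback relays through a small, isolable enol derivative and sets out from 6. Closure with NaOAc in refluxing EtOH under argon, followed by acetylation of the crude ketone (Ac2O, pyridine, DMAP), should give the air-stable 4,6,7-trimethoxy-2-(3,4,5-trimethoxyphenyl)-1-benzofuran-3-yl acetate F5, which can be purified. MeLi (2.1 equiv) in THF at −78 to 0 °C should cleave the enol acetate to lithium 4,6,7-trimethoxy-2-(3,4,5-trimethoxyphenyl)-1-benzofuran-3-olate F6, which is trapped in the flask with TBSCl. The fallback comes back to the route at 8.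

**Further compounds**

F1 | step 5 | 1-(2,3,4,6-tetramethoxyphenyl)ethan-1-one | CC(=O)c1c(OC)cc(OC)c(OC)c1OC
F2 | step 5 | 1-(2-hydroxy-3,4,6-trimethoxyphenyl)ethan-1-one | CC(=O)c1c(OC)cc(OC)c(OC)c1O
F3 | step 5 | (E)-1-(2-hydroxy-3,4,6-trimethoxyphenyl)-3-(3,4,5-trimethoxyphenyl)prop-2-en-1-one | COc1cc(/C=C/C(=O)c2c(OC)cc(OC)c(OC)c2O)cc(OC)c1OC
F4 | step 3 | 2-diazo-1-(2-hydroxy-3,4,6-trimethoxyphenyl)-2-(3,4,5-trimethoxyphenyl)ethan-1-one | COc1cc(C(=[N+]=[N-])C(=O)c2c(OC)cc(OC)c(OC)c2O)cc(OC)c1OC
F5 | step 4 | 4,6,7-trimethoxy-2-(3,4,5-trimethoxyphenyl)-1-benzofuran-3-yl acetate | COc1cc(OC)c2c(OC(C)=O)c(-c3cc(OC)c(OC)c(OC)c3)oc2c1OC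
F6 | step 4 | lithium 4,6,7-trimethoxy-2-(3,4,5-trimethoxyphenyl)-1-benzofuran-3-olate | [Li+].COc1cc(OC)c2c([O-])c(-c3cc(OC)c(OC)c(OC)c3)oc2c1OC
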